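**Retrosynthetic overview**

1. Target ⇒ open-chain (7''S,13''S)-dihydroxy-10''-ketone. Both oxolane rings of the spiroketal close last, together, by acid equilibration.
2. Dihydroxy ketone ⇒ C7''–C8'' bond (spiroketal C2–C3): the phthalide aldehyde as acceptor and a β-zincio ketone (ketone homoenolate) released from a cyclopropanol as donor. The catalyst sets the last carbinol centre.
3. Cyclopropanol ⇒ (S)-γ-valerolactone by Kulinkovich cyclopropanation; the methyl carbinol centre comes from the chiral pool.
4. Phthalide aldehyde ⇒ terminal alkene (ozonolysis) ⇒ o-bromo benzylic alcohol (bromine–lithium exchange, CO2, lactonisation) ⇒ 2-bromo-3,5-dimethoxybenzaldehyde + oct-7-enylzinc (catalytic asymmetric addition sets C3).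
5. Ring order: phthalide lactone first (step 3), then the two spiroketal rings in one operation (step 5).

Assumption: locants C1''–C14'' count the side chain of the open-chain form outward from phthalide C3. The 5,5-spiroketal equilibrates under acid to about 1:1 at the spiro carbon, so that centre is set by equilibration, with the epimer fraction fed back into the same acid treatment. Zn(CH2SiMe3)2 is a distilled stock reagent.

**Route**

Step 1
Reactants: 1 (S)-γ-valerolactone [(5S)-5-methyloxolan-2-one]
Product: 2 1-[(3S)-3-hydroxybutyl]cyclopropan-1-ol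
Conditions: EtMgBr (2.4 equiv, Et2O), Ti(OiPr)4 (20 mol %), THF, 15 °C, slow addition, 3 h; cold 1 M HCl
Reagents that add atoms: ethylmagnesium bromide, CC[Mg]Br
Why: Kulinkovich cyclopropanation, in which the titanacyclopropane formed from EtMgBr and Ti(OiPr)4 adds twice to the lactone carbonyl to give the 1-(ω-hydroxyalkyl)cyclopropanol, and the C–O bond at the stereocentre is never broken, so the S configuration of 1 is carried into 2.

Step 2
Reactants: 3 2-bromo-3,5-dimethoxybenzaldehyde; 4 8-bromooct-1-ene
Product: 7 (1R)-1-(2-bromo-3,5-dimethoxyphenyl)non-8-en-1-ol, via oct-7-enylmagnesium bromide 5 (not isolated), via bis(oct-7-enyl)zinc 6 (not isolated)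
Conditions: 4 (3.4 equiv), Mg, Et2O, reflux; ZnCl2 (0.5 equiv per Grignard), 0 °C to rt, then 1,4-dioxane, filter; Ti(OiPr)4 (1.2 equiv), (1S,2S)-1,2-bis(trifluoromethanesulfonamido)cyclohexane (8 mol %), toluene, −20 °C; 3 (1.0 equiv), 16 h; 1 M HCl
Reagents that add atoms: none
Why: Catalytic asymmetric addition of a dialkylzinc to an aromatic aldehyde under Ti(OiPr)4/bis-sulfonamide control (the ligand enantiomer that gives (R)-1-phenylpropan-1-ol from PhCHO and Et2Zn), which delivers the alkyl group to the Re face and sets the carbinol centre as R, while the aryl bromide, aryl ethers and terminal alkene are inert to the zinc and titanium species.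

Step 3
Reactants: 7 (1R)-1-(2-bromo-3,5-dimethoxyphenyl)non-8-en-1-ol
Product: 10 (3R)-5,7-dimethoxy-3-(oct-7-en-1-yl)-2-benzofuran-1(3H)-one, via aryllithium alkoxide 8 (not isolated), via hydroxy acid 9 (not isolated)
Conditions: n-BuLi (2.2 equiv), THF, −78 °C, 30 min; CO2 (g), −78 °C to 0 °C; 2 M HCl, rt, 2 h
Reagents that add atoms: carbon dioxide, O=C=O
Why: Bromine–lithium exchange on the lithium alkoxide followed by carboxylation puts the carboxyl group between OMe and the carbinol arm, and on acidification the γ-hydroxy acid lactonises spontaneously to the phthalide by acyl substitution, so the benzylic C–O bond and the R centre are untouched.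

Step 4
Reactants: 10 (3R)-5,7-dimethoxy-3-(oct-7-en-1-yl)-2-benzofuran-1(3H)-one
Product: 12 7-[(3R)-5,7-dimethoxy-1-oxo-1,3-dihydro-2-benzofuran-3-yl]heptanal, via ozonide 11 (not isolated)
Conditions: O3, CH2Cl2, −78 °C (Sudan red 7B end point); PPh3 (1.2 equiv), −78 °C to rt
Reagents that add atoms: ozone, [O-][O+]=O
Why: Ozonolysis with reductive work-up, in which the monosubstituted alkene reacts much faster than the lactone-deactivated dimethoxyarene when ozone is dosed to the indicator end point, and the C3 stereocentre is not involved.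

Step 5
Reactants: 2 1-[(3S)-3-hydroxybutyl]cyclopropan-1-ol; 12 7-[(3R)-5,7-dimethoxy-1-oxo-1,3-dihydro-2-benzofuran-3-yl]heptanal
Product: 17 (3R)-5,7-dimethoxy-3-{6-[(2S,5R,7S)-7-methyl-1,6-dioxaspiro[4.4]nonan-2-yl]hexyl}-2-benzofuran-1(3H)-one, via bis-zinc cyclopropoxide 13 (not isolated), via zinc homoenolate 14 (not isolated), via dihydroxy ketone 15 (not isolated), via spiro epimer 16 (not isolated)
Conditions: 2 (2.0 equiv), Zn(CH2SiMe3)2 (4.1 equiv), toluene/THF 10:1, 0 °C to 30 °C, 2 h; Ti(OiPr)4 (2.0 equiv), (1S,2S)-1,2-bis(trifluoromethanesulfonamido)cyclohexane (10 mol %), −20 °C; 12 (1.0 equiv), −20 °C, 24 h; 1 M HCl; then CSA (10 mol %), CH2Cl2, rt, 2 h; preparative HPLC, epimer fraction put back under CSA/CH2Cl2 and re-chromatographed (two passes)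
Reagents that add atoms: none
Why: Proposed new method: a catalytic asymmetric homoaldol reaction of a ketone homoenolate, in which protonolysis of Zn(CH2SiMe3)2 by both OH groups of 2 gives 13, the strained zinc cyclopropoxide opens by migration of zinc from O to C to the β-zincio ketone 14 (a mixed dialkylzinc whose Me3SiCH2 group does not transfer, and whose ketone is buffered as the internal zinc hemiketalate of the C13'' alkoxide, which disfavours both re-closure and α-deprotonation to an enolised homoenolate), and the Ti(OiPr)4/bis-sulfonamide catalyst then transfers the functionalised primary alkyl group to the Re face of 12, setting C7'' as S; the closest known reactions are zinc homoenolates made from cyclopropanols and dialkylzincs, their enantioselective conjugate addition to enones, titanium ester-homoenolate additions to aldehydes, and the Ti(OiPr)4/bis-sulfonamide-catalysed addition of RZnCH2SiMe3 reagents to aliphatic aldehydes; acid then closes both γ-hydroxyls of 15 onto the ketone (thermodynamic spiroketalisation) to give 17 and its spiro epimer 16 in about 1:1, which interconvert under CSA through the ring-opened oxocarbenium ion, so that 16 is not taken out as a compound of its own but its fraction is returned to the equilibration and converted on into 17.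

**Compound list**

1 | (S)-γ-valerolactone, (5S)-5-methyloxolan-2-one | C[C@H]1CCC(=O)O1 | starting material
2 | 1-[(3S)-3-hydroxybutyl]cyclopropan-1-ol | C[C@H](O)CCC1(O)CC1 | intermediate
3 | 2-bromo-3,5-dimethoxybenzaldehyde | COc1cc(OC)c(Br)c(C=O)c1 | starting material
4 | 8-bromooct-1-ene | C=CCCCCCCBr | starting material
5 | oct-7-enylmagnesium bromide | C=CCCCCCC[Mg]Br | intermediate
6 | bis(oct-7-enyl)zinc | C=CCCCCCC[Zn]CCCCCCC=C | intermediate
7 | (1R)-1-(2-bromo-3,5-dimethoxyphenyl)non-8-en-1-ol | COc1cc(OC)c(Br)c(c1)[C@@H](CCCCCCC=C)O | intermediate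
8 | lithium (1R)-1-(2-lithio-3,5-dimethoxyphenyl)non-8-en-1-olate (aryllithium alkoxide) | COc1cc(OC)c([Li])c(c1)[C@@H](CCCCCCC=C)O[Li] | intermediate
9 | 2-[(1R)-1-hydroxynon-8-en-1-yl]-4,6-dimethoxybenzoic acid (hydroxy acid) | COc1cc(OC)c(C(=O)O)c(c1)[C@@H](CCCCCCC=C)O | intermediate
10 | (3R)-5,7-dimethoxy-3-(oct-7-en-1-yl)-2-benzofuran-1(3H)-one | COc1cc(OC)c2c(c1)[C@@H](CCCCCCC=C)OC2=O | intermediate
11 | (3R)-5,7-dimethoxy-3-[6-(1,2,4-trioxolan-3-yl)hexyl]-2-benzofuran-1(3H)-one (ozonide, epimer mixture at the trioxolane carbon) | COc1cc(OC)c2c(c1)[C@@H](CCCCCCC1OCOO1)OC2=O | intermediate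
12 | 7-[(3R)-5,7-dimethoxy-1-oxo-1,3-dihydro-2-benzofuran-3-yl]heptanal | COc1cc(OC)c2c(c1)[C@@H](CCCCCCC=O)OC2=O | intermediate
13 | bis[(trimethylsilylmethyl)zinc] dialkoxide of 2 (bis-zinc cyclopropoxide) | C[C@H](O[Zn]C[Si](C)(C)C)CCC1(O[Zn]C[Si](C)(C)C)CC1 | intermediate
14 | [(6S)-3-oxo-6-{[(trimethylsilylmethyl)zincio]oxy}heptyl](trimethylsilylmethyl)zinc (zinc homoenolate) | C[C@H](O[Zn]C[Si](C)(C)C)CCC(=O)CC[Zn]C[Si](C)(C)C | intermediate
15 | (3R)-3-[(7S,13S)-7,13-dihydroxy-10-oxotetradecyl]-5,7-dimethoxy-2-benzofuran-1(3H)-one (dihydroxy ketone) | COc1cc(OC)c2c(c1)[C@@H](CCCCCC[C@H](O)CCC(=O)CC[C@H](C)O)OC2=O | intermediate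
16 | (3R)-5,7-dimethoxy-3-{6-[(2S,5S,7S)-7-methyl-1,6-dioxaspiro[4.4]nonan-2-yl]hexyl}-2-benzofuran-1(3H)-one (spiro epimer, in acid equilibrium with 17) | COc1cc(OC)c2c(c1)[C@@H](CCCCCC[C@H]1CC[C@]3(CC[C@H](C)O3)O1)OC2=O | intermediate
17 | (3R)-5,7-dimethoxy-3-{6-[(2S,5R,7S)-7-methyl-1,6-dioxaspiro[4.4]nonan-2-yl]hexyl}-2-benzofuran-1(3H)-one | COc1cc(OC)c2c(c1)[C@@H](CCCCCC[C@H]1CC[C@@]3(CC[C@H](C)O3)O1)OC2=O | target

**Summary**

Total step count: 5. Longest linear sequence: 4 steps (3 → 7 → 10 → 12 → 17); step 1 is a one-step side branch.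

Steps most likely to fail:

Step 5. The zinc cyclopropoxide may fail to open, may pass the cyclopropoxide to titanium, or 14 may be deprotonated at the α-carbon and react as an enolised homoenolate instead. The fallback sets out from 2 and 12 and returns at 17. N-iodosuccinimide in MeOH at 0 °C opens 2 to the β-iodo ketone (6S)-6-hydroxy-1-iodoheptan-3-one F1. This is closed in the same flask with HC(OMe)3 and PPTS to the cyclic methyl ketal (5S)-2-(2-iodoethyl)-2-methoxy-5-methyloxolane F2 (anomer mixture, isolated). Iodine–zinc exchange with Et2Zn and catalytic CuI, followed by evacuation, gives the ketal-masked homoenolate bis{2-[(5S)-2-methoxy-5-methyloxolan-2-yl]ethyl}zinc F3, which can neither re-close nor enolise. Its addition to 12 under the same Ti(OiPr)4/(1S,2S)-bis-sulfonamide catalysis, quenched with saturated aqueous NH4Cl, gives the hydroxy ketal (3R)-3-{(7S)-7-hydroxy-9-[(5S)-2-methoxy-5-methyloxolan-2-yl]nonyl}-5,7-dimethoxy-2-benzofuran-1(3H)-one F4. CSA in CH2Cl2 then exchanges the methoxy group for the C7'' hydroxyl and delivers 17 through the same equilibration with its spiro epimer 16 as in step 5. This costs one extra isolated step but uses only established reaction types.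

Step 2. Conversion and ee may suffer with the ortho-bromo, electron-rich aldehyde and a Grignard-derived zinc reagent. The fallback sets out from 3 and the Grignard 5 and returns at 7. Direct addition of 5 to 3 in THF at 0 °C gives racemic 1-(2-bromo-3,5-dimethoxyphenyl)non-8-en-1-ol F5. Dess–Martin periodinane oxidises it to 1-(2-bromo-3,5-dimethoxyphenyl)non-8-en-1-one F6. Asymmetric transfer hydrogenation with RuCl[(R,R)-TsDPEN](p-cymene) in HCO2H/Et3N (the catalyst enantiomer that gives (R)-1-phenylethanol from acetophenone; the alkene is untouched) returns the (R)-alcohol 7.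

Step 4. Ozone may attack the dimethoxyarene. The fallback sets out from 10 and returns at 12. Catalytic OsO4 with NMO in acetone–water gives the diol (3R)-3-(7,8-dihydroxyoctyl)-5,7-dimethoxy-2-benzofuran-1(3H)-one F7 (epimer mixture at C7'', irrelevant), which NaIO4 in THF–water cleaves to 12.

**Further compounds**

F1 | step 5 | (6S)-6-hydroxy-1-iodoheptan-3-one | C[C@H](O)CCC(=O)CCI
F2 | step 5 | (5S)-2-(2-iodoethyl)-2-methoxy-5-methyloxolane | C[C@H]1CCC(CCI)(OC)O1
F3 | step 5 | bis{2-[(5S)-2-methoxy-5-methyloxolan-2-yl]ethyl}zinc | C[C@H]1CCC(CC[Zn]CCC2(OC)CC[C@H](C)O2)(OC)O1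
F4 | step 5 | (3R)-3-{(7S)-7-hydroxy-9-[(5S)-2-methoxy-5-methyloxolan-2-yl]nonyl}-5,7-dimethoxy-2-benzofuran-1(3H)-one | COc1cc(OC)c2c(c1)[C@@H](CCCCCC[C@H](O)CCC1(OC)CC[C@H](C)O1)OC2=O
F5 | step 2 | rac-1-(2-bromo-3,5-dimethoxyphenyl)non-8-en-1-ol | COc1cc(OC)c(Br)c(c1)C(O)CCCCCCC=C
F6 | step 2 | 1-(2-bromo-3,5-dimethoxyphenyl)non-8-en-1-one | COc1cc(OC)c(Br)c(c1)C(=O)CCCCCCC=C
F7 | step 4 | (3R)-3-(7,8-dihydroxyoctyl)-5,7-dimethoxy-2-benzofuran-1(3H)-one | COc1cc(OC)c2c(c1)[C@@H](CCCCCCC(O)CO)OC2=O
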